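At early times, with equivalents and loading held fixed, I used the bench rule that yield in a set time goes with concentration squared, because partner and catalyst were charged in proportion to starting material.

the same everywhere: catalyst 0.1 mol%

| run | starting material | partner | second substrate | remark | time |
|---|---|---|---|---|---|
| north-west | 10 mM | 0.90 equiv | 1 equiv | run made earlier |  |
| north | 65 mM | 0.90 equiv | 1 equiv | run made earlier |  |
| theta | 20 mM | 0.900 equiv | 1.00 equiv |  | 1.0 h |
| gamma | 40 mM | 0.900 equiv | 1.00 equiv |  | 1.0 h |
| epsilon | 80 mM | 0.900 equiv | 1.00 equiv |  | 1.0 h |

- north-west (time / min: target / %): 10.0: 2.1; 20.0: 3.0; 30.0: 3.4; 40.0: 5.1; 50.0: 5.9; 60.0: 6.2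
- north (time / min: target / %): 10.0: 27.2; 20.0: 32.5; 30.0: 31.6; 40.0: 29.2; 50.0: 28.3; 60.0: 26.8

(standard deviation of a reading: 0.5 percentage points)

- percentages count the starting material that a species holds: one side product counts as two
- reactions considered so far: starting material + partner + catalyst -> catalyst + target; second substrate + partner + catalyst -> catalyst + second product; starting material + target -> side product
- "hardly changes" means that all values lie within two and a half points (for a concentration: within two and a half percent of the largest)

* amount of target at the end, in percent of the starting material charged for theta, gamma, epsilon, in this order
* how that number moves from the first to the last of them (rises all the way / falls, then rises / rises, then falls / hardly changes / falls all the way)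

I replaced the north-west curve by its mean, dividing the sum of its readings by the sum of its times, which gave a pace of 0.0734 h⁻¹. Scaled to theta, that pace gave 29.4% in 1.0 h. For gamma it gave 117%, which was impossible. I took an even split of partner between the two substrates as an assumption, so target could reach 45.0%, and for gamma the square law stood above that border.

I therefore used the ratio of the two, the partner load: the square-law yield over the partner's share. It counts the e-foldings of partner in the time, a pseudo-first-order decay with both substrates held at their charges, and partner is the limiting reagent.

partner left = e^(−load)
target made, before any loss to side product = share × (one − partner left)

theta: load 0.653, partner left 52.1%, target made 21.6%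
gamma: load 2.61, partner left 7.35%, target made 41.7%
epsilon: load 10.4, target made 45.0%

The mean treated partner as standing at its charge, but the north-west load of 0.163 put its average partner about 8.15% below charge, so I took the pace to read low by about that much. Target made gained 20 percentage points from theta to gamma, and less from gamma to epsilon, 3.3 points. The north run meanwhile fell from 32.5% at 20.0 min to 26.8% at 60.0 min, so I expected a turn.

The forecast, reasoning that “Taking equal selectivity for the two substrates, the partner splits about evenly”, gave 16.3%, 28.5% and 23%, with the shape rises, then falls.

The flasks gave 18.9%, 28.1% and 23.2%, with the shape rises, then falls.

    starting material + partner + catalyst → catalyst + target (k = 286 M⁻² s⁻¹)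
    second substrate + partner + catalyst → catalyst + second product (k = 287 M⁻² s⁻¹)
    starting material + target → side product (k = 0.00545 M⁻¹ s⁻¹)

Load 0.653 promised theta 52.1% of its partner and the flask held 49%; load 2.61 promised gamma 7.35% and it held 10%. In theta partner fell from 68.4% at 0.500 h to 49% at 1.00 h, and at that last moment target, each step taken net, was being made 2.46 times faster than it was used up. In epsilon partner stood at 1.80% by 0.500 h, and from then to 1.00 h, with starting material and target both present, target went from 30.8% to 23.2% while side product rose from 25.3% to 41.8%.

(The earlier runs and the new flask were computed on assumed constants; noise was put on by code.)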